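The numbers in the tables are calculated on assumed constants.

**The trap.** The capture agent is the limiting reagent of this flask family, its charge being the smallest. Each unit turns one mono adduct into trapped intermediate, so you can write the trap's capacity as 0.300 of the solid substrate charged.

| setting | beta | theta | zeta | Wednesday's | Saturday's | Thursday's |
|---|---|---|---|---|---|---|
| solid substrate | 20 mM | 20 mM | 20 mM | 20 mM | 20 mM | 20 mM |
| partner | 16 mM | 31 mM | 46 mM | 20.0 mM | 30.0 mM | 60.0 mM |
| capture agent | 6 mM | 6 mM | 6 mM | 6.00 mM | 6.00 mM | 6.00 mM |
| remark | run made earlier | run made earlier | run made earlier |  |  |  |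
| time |  |  |  | 5.0 d | 5.0 d | 5.0 d |

| run | time / d | triple product / % | bis adduct / % | solid substrate / % |
|---|---|---|---|---|
| beta | 1.04 | 0 | 3 | 84 |
| beta | 2.08 | 0 | 2 | 81 |
| beta | 3.00 | 3 | 5 | 72 |
| beta | 4.00 | 1 | 3 | 69 |
| beta | 5.00 | 0 | 9 | 70 |
| theta | 0.417 | 0 | 3 | 89 |
| theta | 1.25 | 0 | 4 | 78 |
| theta | 2.50 | 1 | 8 | 61 |
| theta | 4.00 | 4 | 11 | 49 |
| theta | 5.00 | 6 | 13 | 40 |
| zeta | 0.417 | 0 | 5 | 88 |
| zeta | 0.833 | 2 | 6 | 80 |
| zeta | 1.25 | 4 | 3 | 76 |
| zeta | 2.50 | 2 | 13 | 52 |
| zeta | 5.00 | 18 | 22 | 22 |

(readings scatter by 2 percentage points)

- for bis adduct the crystals are counted in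
- as a solid, counted per litre of solution: crystals, solid substrate
- the earlier runs were read with a standard deviation of 2 percentage points
- on the list of suspects stand: starting material + partner -> mono adduct; partner + mono adduct -> bis adduct; partner + bis adduct -> triple product; crystals <-> bis adduct; mono adduct + capture agent -> trapped intermediate; solid substrate <-> starting material
- at the start none of the solid substrate is in solution

* how much triple product is there at the end, in percent of the solid substrate charged: for each flask in turn (Wednesday's, Saturday's, Thursday's)

**The start.** In the theta run, the solid substrate readings fall by 0.101 d⁻¹ of its charge between 1.25 d and 5.00 d. The zeta slope over the same times is 1.42 times that, against 1.48 times the partner. So I take the rate as proportional to partner charged, which gives Wednesday's flask 0.0654 d⁻¹.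

**The slowing.** I count one slowing: filling the trap uses partner. For Wednesday's flask my rate stands at 0.700 of its start once the trap is full, and averages 0.850 of it on the way. The average is 0.900 in Saturday's flask and 0.950 in Thursday's.

**Fill time.** Call the fill time the capacity divided by that average rate, supposing the trap takes all that reacts: 5.40 d for Wednesday's flask, 3.40 d for Saturday's and 1.61 d for Thursday's. Set against 5.0 d, my reckoning has Wednesday's flask still filling and Thursday's with 3.39 d to spare. My reckoning gives these times, not percentages.

**The forecast.** It says 1%, 5.5% and 33%, calling Wednesday's flask “barely past the trap”.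

**The result.** The flasks give 2.65%, 7.54% and 31.6%, within the forecast's tolerance.

    starting material + partner → mono adduct (k = 0.0496 L mol⁻¹ min⁻¹)
    partner + mono adduct → bis adduct (k = 0.116 L mol⁻¹ min⁻¹)
    partner + bis adduct → triple product (k = 0.00930 L mol⁻¹ min⁻¹)
    crystals ⇌ bis adduct, rate k4*(cs4 - [bis adduct]) while solid is left; crystals form when [bis adduct] > cs4 (solubility = 16.0 mM, k = 1.19 min⁻¹)
    mono adduct + capture agent → trapped intermediate (k = 1.99 L mol⁻¹ min⁻¹)
    solid substrate ⇌ starting material, rate k6*(cs6 - [starting material]) while solid is left; crystals form when [starting material] > cs6 (solubility = 1.50 mM, k = 0.00764 min⁻¹)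

**The leak.** Wednesday's flask, with its fill time of 5.40 d, ends with 13% of its capture agent left, yet triple product stands at 2.65%. At that moment, capture uses mono adduct 1.2 times as fast as the path to bis adduct does, whereas the fill time supposed that the trap takes all. Thursday's flask passes its 1.61 d and still holds 19.2% of its capture agent at 2.50 d, with triple product at 11.3%; at 5.00 d the trapped intermediate stands at 29.8%.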